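The route is built on one disconnection: the O‑bridged nine‑membered ether is cut back to a six‑membered one. Because the methylene‑bearing carbon C7 lies two atoms (through C8) from bridge carbon C9 in the oxonane ring, C8–C9 and O–C9 can both come from a [2,3] shift of an allyl oxonium ylide. One copper‑catalysed operation on a diazoketone therefore closes the tetrahydrofuranone (O, C2, C1, C10, C9), enlarges a tetrahydropyran by three atoms to the oxonene and sets C9. The precursor is a 2,6‑cis tetrahydropyran that already holds C2, C3(Me)(OSiEt3) and C4(OSiEt3), with CH2COCHN2 on C2 and a 2‑(trimethylsilylmethyl)vinyl group on C6.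

Key step: step 13

Remarks on the chemistry (one line each):
- Asbestinin numbering is used throughout: C2/C9 are the ether‑bridge carbons, C1/C10 the ring‑fusion carbons, C3 the C(Me)–O carbon, C4 the CH–OAc carbon, C7 the methylene‑bearing carbon, C11 the acyloxy carbon, C12 and C15 the methyl‑bearing CH carbons, C16 the OCH2 carbon.
- C2, C3 and C4 of diazoketone 22 and C9 of ketone 24 were checked atom by atom against the target and need no correction. The ring alkene of 24 is the cis (ring‑Z) isomer, whose CIP descriptor is E only because CH2SiMe3 outranks C8.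
- Precursor design: both the C3 and the C4 oxygen carry triethylsilyl groups. They are removed together after the hydroboration, and C4 is acetylated before the C11 hydroxyl exists, so the three hydroxyls of the target never have to be told apart.
- Assumptions: methyl (R)‑glycidate, (R)‑2‑hydroxyoctanoic acid and ethyl (Z)‑prop‑1‑enyl ether are bought as single isomers (the last is otherwise made in one operation from allyl ethyl ether with KOt‑Bu in DMSO).

Step 1
Reactants: 1 methyl (R)-oxirane-2-carboxylate; 2 vinylmagnesium bromide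
Product: 3 methyl (R)-2-hydroxypent-4-enoate
Conditions: 2 (1.3 equiv), CuI (10 mol%), THF, −78 → −40 °C; aq. NH4Cl
Reagents that add atoms: none
Why: Copper‑catalysed SN2 opening of the epoxide at its unsubstituted carbon by the vinyl Grignard reagent leaves the stereocentre untouched, so the (R) centre of 1 becomes C6 of the later pyran.

Step 2
Reactants: 3 methyl (R)-2-hydroxypent-4-enoate; 4 (trimethylsilyl)methylmagnesium chloride
Product: 6 (R)-2-[(trimethylsilyl)methyl]hexa-1,5-dien-3-ol, via bis(silylmethyl) carbinol 5 (not isolated)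
Conditions: 4 (5 equiv), anhydrous CeCl3 (5 equiv), THF, −78 °C → rt; aq. NH4Cl; then SiO2, CH2Cl2, rt
Reagents that add atoms: none
Why: Bunnelle allylsilane synthesis, in which the organocerium reagent adds twice to the ester (one further equivalent is spent on the hydroxyl) and Peterson elimination of carbinol 5 on silica gives the 2‑(silylmethyl)allyl unit without touching C6.

Step 3
Reactants: 6 (R)-2-[(trimethylsilyl)methyl]hexa-1,5-dien-3-ol; 7 methacryloyl chloride
Product: 8 (R)-2-[(trimethylsilyl)methyl]hexa-1,5-dien-3-yl 2-methylprop-2-enoate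
Conditions: 7, Et3N, DMAP (cat.), CH2Cl2, 0 °C
Reagents that add atoms: none
Why: DMAP‑catalysed acylation of the secondary allylic alcohol proceeds at oxygen with retention at C6.

Step 4
Reactants: 8 (R)-2-[(trimethylsilyl)methyl]hexa-1,5-dien-3-yl 2-methylprop-2-enoate
Product: 9 (R)-3-methyl-6-[3-(trimethylsilyl)prop-1-en-2-yl]-5,6-dihydro-2H-pyran-2-one
Conditions: second-generation Grubbs catalyst RuCl2(=CHPh)(PCy3)(H2IMes) (5 mol%), PhMe, 80 °C
Reagents that add atoms: none
Why: Ring‑closing metathesis of the allyl and methacrylate alkenes should give the six‑membered unsaturated lactone, because the hindered 1,1‑disubstituted allylsilane alkene could only close a four‑ or a tetrasubstituted five‑membered ring and stays out.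

Step 5
Reactants: 9 (R)-3-methyl-6-[3-(trimethylsilyl)prop-1-en-2-yl]-5,6-dihydro-2H-pyran-2-one
Product: 11 (4S,6R)-4-hydroxy-3-methyl-6-[3-(trimethylsilyl)prop-1-en-2-yl]tetrahydro-2H-pyran-2-one (C3 epimers), via boryl lactone 10 (not isolated)
Conditions: B2pin2 (1.1 equiv), CuCl (5 mol%), DPEphos (5 mol%), NaOt-Bu (10 mol%), MeOH (2 equiv), THF, rt; then NaBO3·4H2O, THF/H2O, rt
Reagents that add atoms: bis(pinacolato)diboron, CC1(C)OB(OC1(C)C)B1OC(C)(C)C(C)(C)O1 (boron of 10 only); sodium perborate, [Na+].[O-]OB=O (hydroxyl oxygen of 11)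
Why: Copper‑catalysed conjugate borylation followed by stereoretentive oxidation of the C–B bond should place the C4 oxygen trans to the C6 substituent, because the boryl copper species adds axially to the half‑chair lactone on the face opposite the pseudo‑equatorial C6 group (C3 stays a mixture and is re‑formed in step 7).

Step 6
Reactants: 11 (4S,6R)-4-hydroxy-3-methyl-6-[3-(trimethylsilyl)prop-1-en-2-yl]tetrahydro-2H-pyran-2-one
Product: 12 (4S,6R)-3-methyl-4-(triethylsilyloxy)-6-[3-(trimethylsilyl)prop-1-en-2-yl]tetrahydro-2H-pyran-2-one (C3 epimers)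
Conditions: Et3SiCl, imidazole, DMF, 0 °C → rt
Reagents that add atoms: chlorotriethylsilane, CC[Si](Cl)(CC)CC
Why: Standard silylation of the secondary alcohol under buffered conditions that do not provoke β‑elimination of the β‑hydroxy lactone.

Step 7
Reactants: 12 (4S,6R)-3-methyl-4-(triethylsilyloxy)-6-[3-(trimethylsilyl)prop-1-en-2-yl]tetrahydro-2H-pyran-2-one
Product: 13 (3R,4S,6R)-3-hydroxy-3-methyl-4-(triethylsilyloxy)-6-[3-(trimethylsilyl)prop-1-en-2-yl]tetrahydro-2H-pyran-2-one
Conditions: KN(SiMe3)2 (1.2 equiv), THF, −78 °C; 2-(phenylsulfonyl)-3-phenyloxaziridine, −78 °C; aq. NH4Cl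
Reagents that add atoms: 2-(phenylsulfonyl)-3-phenyloxaziridine, O=S(=O)(N1OC1c1ccccc1)c1ccccc1
Why: Davis enolate hydroxylation, in which the oxaziridine should approach the planar C3 enolate from the face opposite the pseudo‑axial C4 silyloxy group and so give the tertiary C3–OH trans to C4–O and cis to the C6 side chain.

Step 8
Reactants: 13 (3R,4S,6R)-3-hydroxy-3-methyl-4-(triethylsilyloxy)-6-[3-(trimethylsilyl)prop-1-en-2-yl]tetrahydro-2H-pyran-2-one
Product: 14 (3R,4S,6R)-3-methyl-3,4-bis(triethylsilyloxy)-6-[3-(trimethylsilyl)prop-1-en-2-yl]tetrahydro-2H-pyran-2-one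
Conditions: Et3SiOTf, 2,6-lutidine, CH2Cl2, −78 → 0 °C
Reagents that add atoms: triethylsilyl trifluoromethanesulfonate, CC[Si](CC)(CC)OS(=O)(=O)C(F)(F)F
Why: The silyl triflate is reactive enough to cap the hindered tertiary alcohol, which must be masked so that it cannot intercept the carbenoid in step 13.

Step 9
Reactants: 14 (3R,4S,6R)-3-methyl-3,4-bis(triethylsilyloxy)-6-[3-(trimethylsilyl)prop-1-en-2-yl]tetrahydro-2H-pyran-2-one
Product: 15 (3R,4S,6R)-3-methyl-3,4-bis(triethylsilyloxy)-6-[3-(trimethylsilyl)prop-1-en-2-yl]tetrahydro-2H-pyran-2-ol (anomers)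
Conditions: i-Bu2AlH (1.2 equiv), CH2Cl2, −78 °C; Rochelle salt
Reagents that add atoms: none
Why: Low‑temperature hydride reduction of the lactone stops at the aluminium hemiacetal and gives the lactol on work‑up.

Step 10
Reactants: 15 (3R,4S,6R)-3-methyl-3,4-bis(triethylsilyloxy)-6-[3-(trimethylsilyl)prop-1-en-2-yl]tetrahydro-2H-pyran-2-ol; 16 ethyl (triphenylphosphoranylidene)acetate
Product: 18 ethyl 2-[(2R,3S,4S,6R)-3-methyl-3,4-bis(triethylsilyloxy)-6-[3-(trimethylsilyl)prop-1-en-2-yl]tetrahydro-2H-pyran-2-yl]acetate, via hydroxy enoate 17 (not isolated)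
Conditions: 16 (2.5 equiv), PhMe, 100 °C; then DBU (0.3 equiv), rt → 50 °C
Reagents that add atoms: none
Why: Wittig olefination of the ring‑opened hydroxy aldehyde gives (E)-enoate 17, whose C6 hydroxyl then adds by a 6‑exo‑trig oxa‑Michael reaction, and under equilibrating base the 2,6‑cis tetrahydropyran with both C2 and C6 substituents equatorial is the thermodynamic product, which sets C2.

Step 11
Reactants: 18 ethyl 2-[(2R,3S,4S,6R)-3-methyl-3,4-bis(triethylsilyloxy)-6-[3-(trimethylsilyl)prop-1-en-2-yl]tetrahydro-2H-pyran-2-yl]acetate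
Product: 19 2-[(2R,3S,4S,6R)-3-methyl-3,4-bis(triethylsilyloxy)-6-[3-(trimethylsilyl)prop-1-en-2-yl]tetrahydro-2H-pyran-2-yl]acetic acid
Conditions: LiOH·H2O, THF/MeOH/H2O, rt; 1 M HCl to pH 4
Reagents that add atoms: lithium hydroxide, [Li+].[OH-]
Why: Mild saponification of the unhindered ethyl ester is expected to leave the hindered silyl ethers and the β‑alkoxy linkage intact.

Step 12
Reactants: 19 2-[(2R,3S,4S,6R)-3-methyl-3,4-bis(triethylsilyloxy)-6-[3-(trimethylsilyl)prop-1-en-2-yl]tetrahydro-2H-pyran-2-yl]acetic acid; 20 (trimethylsilyl)diazomethane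
Product: 22 1-diazo-3-[(2R,3S,4S,6R)-3-methyl-3,4-bis(triethylsilyloxy)-6-[3-(trimethylsilyl)prop-1-en-2-yl]tetrahydro-2H-pyran-2-yl]propan-2-one, via mixed anhydride 21 (not isolated)
Conditions: i-BuOCOCl, Et3N, THF, −15 °C; then 20 (2.5 equiv), MeCN/THF, 0 °C → rt
Reagents that add atoms: isobutyl chloroformate, CC(C)COC(Cl)=O (carbonate unit of 21 only)
Why: Activation as the mixed carbonic anhydride and C‑acylation of the silyl diazomethane with loss of silicon gives the terminal α‑diazoketone without exposing the allylsilane or the silyl ethers to acid.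

Step 13
Reactants: 22 1-diazo-3-[(2R,3S,4S,6R)-3-methyl-3,4-bis(triethylsilyloxy)-6-[3-(trimethylsilyl)prop-1-en-2-yl]tetrahydro-2H-pyran-2-yl]propan-2-one
Product: 24 bridged oxonene furanone (C10 ketone, C1 methylene, cis C6=C7 ring alkene with CH2SiMe3 on C7, 3-Me, 3,4-bis(OSiEt3), 2,9-cis ether bridge), via oxonium ylide 23 (not isolated)
Conditions: Cu(hfacac)2 [Cu(CF3COCHCOCF3)2] (5 mol%), CH2Cl2, reflux, slow addition of 22
Reagents that add atoms: none
Why: Copper bis(hexafluoroacetylacetonate) decomposes the diazoketone to an electrophilic copper carbenoid at C9, which is captured by a lone pair of the pyran oxygen to give the fused oxonium ylide 23 or its copper‑bound equivalent. A concerted suprafacial [2,3]‑sigmatropic shift through a five‑membered envelope transition state then joins C9 to the alkene terminus C8, breaks O–C6 and moves the double bond to C6=C7; the closest known reaction type is the copper‑catalysed oxonium ylide formation and [2,3] rearrangement of allylic ethers, as used for the ring expansion of 6‑vinyl tetrahydropyranyl diazoketones to bridged medium‑ring ethers. The furanone ring (O, C2, C1, C10, C9) is closed by attack of oxygen on the carbenoid carbon in a five‑membered cyclisation, whereas the nine‑membered ring is not closed directly but arises by three‑atom enlargement of the pyran. The only new stereocentre, C9, is controlled by C2, because the ether bridge across the oxonene can only be cis, so H9 and H2 end on the same side. The step needs ylide formation at the ring oxygen to beat C–H insertion, cyclopropanation of the allylsilane and attack by the C3 silyloxy oxygen, which the five‑membered closure, the bulky silyl group on the tertiary oxygen and the electron‑poor catalyst should secure, and it needs the [2,3] over the [1,2] shift, which the cis C2/C6 arrangement favours by holding C8 over the ylide carbon. The ring alkene is expected mainly as the cis isomer, and either isomer would serve because this geometry is erased in step 27.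

Step 14
Reactants: 24 bridged oxonene furanone
Product: 25 C10 enol triflate of 24 (C1=C10 double bond)
Conditions: NaN(SiMe3)2, THF, −78 °C; PhNTf2, −78 → −40 °C
Reagents that add atoms: N-phenylbis(trifluoromethanesulfonimide), O=S(=O)(N(c1ccccc1)S(=O)(=O)C(F)(F)F)C(F)(F)F
Why: Kinetic deprotonation should occur at the C1 methylene (the C9 bridge hydrogen is hindered and its enolate would be a strained bridgehead alkene) and the enolate is O‑triflated.

Step 15
Reactants: 26 ethyl (Z)-prop-1-enyl ether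
Product: 28 (E)-tributyl(1-ethoxyprop-1-en-1-yl)stannane (methyl cis to ethoxy), via lithioalkene 27 (not isolated)
Conditions: t-BuLi (0.95 equiv), THF, −78 → −10 °C; Bu3SnCl, −78 °C → rt
Reagents that add atoms: tert-butyllithium, [Li]C(C)(C)C (lithium of 27 only); tributyltin chloride, CCCC[Sn](Cl)(CCCC)CCCC
Why: α‑Lithiation of the enol ether and stannylation both proceed with retention of alkene geometry, so the methyl group stays cis to the ethoxy group.

Step 16
Reactants: 25 C10 enol triflate; 28 (E)-tributyl(1-ethoxyprop-1-en-1-yl)stannane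
Product: 29 2-ethoxy diene (C1=C10–C11(OEt)=C12H–CH3, methyl cis to ethoxy and trans to C10)
Conditions: Pd(PPh3)4 (5 mol%), LiCl (3 equiv), CuI (10 mol%), THF, 65 °C
Reagents that add atoms: none
Why: Stille coupling of the enol triflate with the α‑alkoxyalkenylstannane keeps the geometry of both partners, giving a diene whose C12 methyl points outward in the s‑cis form.

Step 17
Reactants: 29 2-ethoxy diene; 30 but-3-en-2-one
Product: 32 hydrobenzofuran-fused oxonene (14-acetyl trans to C2, 12-methyl cis to C2, C10=C11 enol ether, H1 trans to H2), via cycloadduct epimers 31 (not isolated)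
Conditions: 30 (10 equiv), BHT (cat.), PhMe, 100 °C (sealed tube); then K2CO3, MeOH, rt
Reagents that add atoms: none
Why: Thermal Diels–Alder reaction in which the 2‑ethoxy group directs the enone to the para orientation (C12–C13 and C1–C14 bonds), the enone adds to the diene face turned away from the nine‑membered ring (sets C1), suprafacial addition places the outward C12 methyl cis to C2 (sets C12), and base equilibration of the acetyl‑bearing carbon gives the trans, equatorial C14 isomer.

Step 18
Reactants: 32 14-acetyl tricycle; 33 methyltriphenylphosphonium bromide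
Product: 34 14-isopropenyl tricycle (C10=C11 enol ether retained)
Conditions: 33, KOt-Bu, THF, 0 °C → reflux
Reagents that add atoms: none
Why: Wittig methylenation of the methyl ketone, in which the basic ylide can only return C14 to its already thermodynamic configuration.

Step 19
Reactants: 34 14-isopropenyl tricycle
Product: 36 C16 primary alcohol (C15 as in the target), via alkylborane 35 (not isolated)
Conditions: 9-BBN (2 equiv), THF, 0 °C → rt; then NaOH, H2O2, 0 °C
Reagents that add atoms: 9-borabicyclo[3.3.1]nonane, B1C2CCCC1CCC2 (boron unit of 35 only); hydrogen peroxide, OO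
Why: Anti‑Markovnikov hydroboration–oxidation, in which the bulky borane should react only with the 1,1‑disubstituted isopropenyl group (not the trisubstituted allylsilane or the tetrasubstituted enol ether) and attack the alkene face turned away from C1 in the rotamer with C14–H eclipsing the C=C bond, which sets C15.

Step 20
Reactants: 36 C16 primary alcohol
Product: 37 C3,C4,C16 triol
Conditions: Bu4NF (2.5 equiv), THF, 0 °C → rt
Reagents that add atoms: none
Why: Fluoride cleaves both triethylsilyl ethers in one operation under basic conditions that spare the enol ether and, at this temperature, the allylsilane.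

Step 21
Reactants: 37 C3,C4,C16 triol
Product: 39 tetracyclic oxepane (C3–O–C16 ether, free C4–OH), via primary triflate 38 (not isolated)
Conditions: Tf2O (1.05 equiv), 2,6-lutidine (4 equiv), CH2Cl2, −78 → 0 °C
Reagents that add atoms: trifluoromethanesulfonic anhydride, O=S(=O)(OS(=O)(=O)C(F)(F)F)C(F)(F)F (triflyl group of 38 only)
Why: The primary hydroxyl should be triflated selectively at low temperature and displaced by the tertiary C3 hydroxyl in a 7‑exo‑tet etherification, since closure through the C4 hydroxyl would need an eight‑membered ring.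

Step 22
Reactants: 39 tetracyclic oxepane
Product: 40 C4 acetate
Conditions: Ac2O, DMAP, pyridine, CH2Cl2, rt
Reagents that add atoms: acetic anhydride, CC(=O)OC(C)=O
Why: DMAP‑catalysed acetylation of the only remaining hydroxyl.

Step 23
Reactants: 40 C4 acetate
Product: 41 C11 ketone (H10 cis to H1, 12-methyl unchanged)
Conditions: 0.5 M aq. HCl, THF, 0 °C; aq. NaHCO3
Reagents that add atoms: water, O
Why: Mild hydrolysis of the tetrasubstituted enol ether, in which protonation at C10 on the face bearing H1 should give the cis ring fusion (sets C10) under conditions too mild to protodesilylate the allylsilane or enolise the ketone toward C12.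

Step 24
Reactants: 41 C11 ketone
Product: 42 C11 alcohol (OH cis to the C12 methyl and to C9)
Conditions: NaBH4, CeCl3·7H2O, MeOH, −40 °C
Reagents that add atoms: none
Why: Luche‑type reduction, in which hydride should attack C11 from the face opposite the two flanking axial groups (C9 on C10 and the C12 methyl), giving the equatorial alcohol and setting C11 before the sensitive ketone can epimerise.

Step 25
Reactants: 43 (R)-2-hydroxyoctanoic acid
Product: 45 (R)-2-(triethylsilyloxy)octanoic acid, via silyl ester 44 (not isolated)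
Conditions: Et3SiCl (2.4 equiv), imidazole, DMF, rt; then K2CO3, MeOH/H2O, 0 °C; pH 4 buffer
Reagents that add atoms: chlorotriethylsilane, CC[Si](Cl)(CC)CC
Why: Bis‑silylation followed by selective methanolysis of the far more labile silyl ester frees the acid while the α‑oxygen stays protected.

Step 26
Reactants: 42 C11 alcohol; 45 (R)-2-(triethylsilyloxy)octanoic acid
Product: 46 C11 (R)-2-(triethylsilyloxy)octanoate
Conditions: DCC, DMAP (0.2 equiv), CH2Cl2, 0 °C → rt
Reagents that add atoms: none
Why: Steglich esterification of the equatorial secondary alcohol by acyl transfer, which does not touch the stereocentres of either partner.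

Step 27
Reactants: 46 C11 (R)-2-(triethylsilyloxy)octanoate
Product: 47 target CNP0132024.3 (4-acetoxy-11-[(R)-2-hydroxyoctanoyloxy] asbestinin with C7 exocyclic methylene)
Conditions: CF3CO2H (5 equiv), CH2Cl2 (trace H2O), −10 → 0 °C; aq. NaHCO3
Reagents that add atoms: none
Why: Acid‑mediated protodesilylation (SE2′), in which protonation at C6 gives the β‑silyl‑stabilised C7 cation that loses silicon to form the exocyclic C7 methylene from either alkene isomer, while the same acid cleaves the triethylsilyl ether.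

Compound list
1 | methyl (R)-oxirane-2-carboxylate | COC(=O)[C@H]1CO1 | starting material
2 | vinylmagnesium bromide | C=C[Mg]Br | starting material
3 | methyl (R)-2-hydroxypent-4-enoate | COC(=O)[C@@H](CC=C)O | intermediate
4 | (trimethylsilyl)methylmagnesium chloride | C[Si](C)(C)C[Mg]Cl | starting material
5 | (3R)-1-(trimethylsilyl)-2-[(trimethylsilyl)methyl]hex-5-ene-2,3-diol | C=CC[C@@H](O)C(O)(C[Si](C)(C)C)C[Si](C)(C)C | intermediate (not isolated)
6 | (R)-2-[(trimethylsilyl)methyl]hexa-1,5-dien-3-ol | C=C(C[Si](C)(C)C)[C@@H](CC=C)O | intermediate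
7 | methacryloyl chloride | C=C(C)C(Cl)=O | starting material
8 | (R)-2-[(trimethylsilyl)methyl]hexa-1,5-dien-3-yl 2-methylprop-2-enoate | C=C(C[Si](C)(C)C)[C@@H](CC=C)OC(=O)C(C)=C | intermediate
9 | (R)-3-methyl-6-[3-(trimethylsilyl)prop-1-en-2-yl]-5,6-dihydro-2H-pyran-2-one | C=C(C[Si](C)(C)C)[C@H]1CC=C(C)C(=O)O1 | intermediate
10 | (4S,6R)-3-methyl-4-(4,4,5,5-tetramethyl-1,3,2-dioxaborolan-2-yl)-6-[3-(trimethylsilyl)prop-1-en-2-yl]tetrahydro-2H-pyran-2-one (C3 epimers, boron trans to the C6 group) | C=C(C[Si](C)(C)C)[C@H]1C[C@H](B2OC(C)(C)C(C)(C)O2)C(C)C(=O)O1 | intermediate (not isolated)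
11 | (4S,6R)-4-hydroxy-3-methyl-6-[3-(trimethylsilyl)prop-1-en-2-yl]tetrahydro-2H-pyran-2-one (C3 epimers) | C=C(C[Si](C)(C)C)[C@H]1C[C@H](O)C(C)C(=O)O1 | intermediate
12 | (4S,6R)-3-methyl-4-(triethylsilyloxy)-6-[3-(trimethylsilyl)prop-1-en-2-yl]tetrahydro-2H-pyran-2-one (C3 epimers) | C=C(C[Si](C)(C)C)[C@H]1C[C@H](O[Si](CC)(CC)CC)C(C)C(=O)O1 | intermediate
13 | (3R,4S,6R)-3-hydroxy-3-methyl-4-(triethylsilyloxy)-6-[3-(trimethylsilyl)prop-1-en-2-yl]tetrahydro-2H-pyran-2-one | C=C(C[Si](C)(C)C)[C@H]1C[C@H](O[Si](CC)(CC)CC)[C@@](C)(O)C(=O)O1 | intermediate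
14 | (3R,4S,6R)-3-methyl-3,4-bis(triethylsilyloxy)-6-[3-(trimethylsilyl)prop-1-en-2-yl]tetrahydro-2H-pyran-2-one | C=C(C[Si](C)(C)C)[C@H]1C[C@H](O[Si](CC)(CC)CC)[C@@](C)(O[Si](CC)(CC)CC)C(=O)O1 | intermediate
15 | (3R,4S,6R)-3-methyl-3,4-bis(triethylsilyloxy)-6-[3-(trimethylsilyl)prop-1-en-2-yl]tetrahydro-2H-pyran-2-ol (anomers) | C=C(C[Si](C)(C)C)[C@H]1C[C@H](O[Si](CC)(CC)CC)[C@@](C)(O[Si](CC)(CC)CC)C(O)O1 | intermediate
16 | ethyl (triphenylphosphoranylidene)acetate | CCOC(=O)C=P(c1ccccc1)(c1ccccc1)c1ccccc1 | starting material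
17 | ethyl (2E,4S,5S,7R)-7-hydroxy-4-methyl-4,5-bis(triethylsilyloxy)-8-[(trimethylsilyl)methyl]nona-2,8-dienoate | CCOC(=O)/C=C/[C@](C)(O[Si](CC)(CC)CC)[C@@H](O[Si](CC)(CC)CC)C[C@@H](O)C(=C)C[Si](C)(C)C | intermediate (not isolated)
18 | ethyl 2-[(2R,3S,4S,6R)-3-methyl-3,4-bis(triethylsilyloxy)-6-[3-(trimethylsilyl)prop-1-en-2-yl]tetrahydro-2H-pyran-2-yl]acetate | C=C(C[Si](C)(C)C)[C@H]1C[C@H](O[Si](CC)(CC)CC)[C@@](C)(O[Si](CC)(CC)CC)[C@@H](CC(=O)OCC)O1 | intermediate
19 | 2-[(2R,3S,4S,6R)-3-methyl-3,4-bis(triethylsilyloxy)-6-[3-(trimethylsilyl)prop-1-en-2-yl]tetrahydro-2H-pyran-2-yl]acetic acid | C=C(C[Si](C)(C)C)[C@H]1C[C@H](O[Si](CC)(CC)CC)[C@@](C)(O[Si](CC)(CC)CC)[C@@H](CC(=O)O)O1 | intermediate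
20 | (trimethylsilyl)diazomethane | C[Si](C)(C)C=[N+]=[N-] | starting material
21 | isobutyl carbonic anhydride of acid 19 | C=C(C[Si](C)(C)C)[C@H]1C[C@H](O[Si](CC)(CC)CC)[C@@](C)(O[Si](CC)(CC)CC)[C@@H](CC(=O)OC(=O)OCC(C)C)O1 | intermediate (not isolated)
22 | 1-diazo-3-[(2R,3S,4S,6R)-3-methyl-3,4-bis(triethylsilyloxy)-6-[3-(trimethylsilyl)prop-1-en-2-yl]tetrahydro-2H-pyran-2-yl]propan-2-one | C=C(C[Si](C)(C)C)[C@H]1C[C@H](O[Si](CC)(CC)CC)[C@@](C)(O[Si](CC)(CC)CC)[C@@H](CC(=O)C=[N+]=[N-])O1 | intermediate (key-step precursor)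
23 | bicyclic oxonium ylide (O+ bonded to C2, C6 and C9; carbanion at C9) | C=C(C[Si](C)(C)C)[C@H]1C[C@H](O[Si](CC)(CC)CC)[C@@](C)(O[Si](CC)(CC)CC)[C@H]2CC(=O)[CH-][O+]12 | intermediate (not isolated)
24 | bridged oxonene furanone (11-oxabicyclo[6.2.1]undecenone skeleton; C10 ketone, cis C6=C7 ring alkene, 7-CH2SiMe3, 3-Me, 3,4-bis(OSiEt3)) | C[Si](C)(C)C/C1=C/C[C@H](O[Si](CC)(CC)CC)[C@@](C)(O[Si](CC)(CC)CC)[C@H]2CC(=O)[C@@H](C1)O2 | intermediate (key-step product)
25 | C10 enol triflate of 24 | C[Si](C)(C)C/C1=C/C[C@H](O[Si](CC)(CC)CC)[C@@](C)(O[Si](CC)(CC)CC)[C@H]2C=C(OS(=O)(=O)C(F)(F)F)[C@@H](C1)O2 | intermediate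
26 | ethyl (Z)-prop-1-enyl ether | CCO/C=C\C | starting material
27 | (Z)-(1-ethoxyprop-1-en-1-yl)lithium | C/C=C(\OCC)[Li] | intermediate (not isolated)
28 | (E)-tributyl(1-ethoxyprop-1-en-1-yl)stannane | C/C=C(\OCC)[Sn](CCCC)(CCCC)CCCC | intermediate
29 | 2-ethoxy diene (C10 bears the 1-ethoxyprop-1-enyl group, methyl cis to ethoxy) | C[Si](C)(C)C/C1=C/C[C@H](O[Si](CC)(CC)CC)[C@@](C)(O[Si](CC)(CC)CC)[C@H]2C=C(/C(OCC)=C/C)[C@@H](C1)O2 | intermediate
30 | but-3-en-2-one | C=CC(C)=O | starting material
31 | Diels–Alder adduct as C14 epimers | C[Si](C)(C)C/C1=C/C[C@H](O[Si](CC)(CC)CC)[C@@](C)(O[Si](CC)(CC)CC)[C@H]2[C@@H]3C(C(C)=O)C[C@H](C)C(OCC)=C3[C@@H](C1)O2 | intermediate (not isolated)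
32 | 14-acetyl tricycle (acetyl trans to C2, 12-Me cis to C2, C10=C11 enol ether) | C[Si](C)(C)C/C1=C/C[C@H](O[Si](CC)(CC)CC)[C@@](C)(O[Si](CC)(CC)CC)[C@H]2[C@@H]3[C@@H](C(C)=O)C[C@H](C)C(OCC)=C3[C@@H](C1)O2 | intermediate
33 | methyltriphenylphosphonium bromide | C[P+](c1ccccc1)(c1ccccc1)c1ccccc1.[Br-] | starting material
34 | 14-isopropenyl tricycle | C[Si](C)(C)C/C1=C/C[C@H](O[Si](CC)(CC)CC)[C@@](C)(O[Si](CC)(CC)CC)[C@H]2[C@@H]3[C@@H](C(C)=C)C[C@H](C)C(OCC)=C3[C@@H](C1)O2 | intermediate
35 | C16 B-alkyl-9-borabicyclo[3.3.1]nonane | C[Si](C)(C)C/C1=C/C[C@H](O[Si](CC)(CC)CC)[C@@](C)(O[Si](CC)(CC)CC)[C@H]2[C@@H]3[C@@H]([C@H](C)CB4C5CCCC4CCC5)C[C@H](C)C(OCC)=C3[C@@H](C1)O2 | intermediate (not isolated)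
36 | C16 primary alcohol (C15 set) | C[Si](C)(C)C/C1=C/C[C@H](O[Si](CC)(CC)CC)[C@@](C)(O[Si](CC)(CC)CC)[C@H]2[C@@H]3[C@@H]([C@H](C)CO)C[C@H](C)C(OCC)=C3[C@@H](C1)O2 | intermediate
37 | C3,C4,C16 triol | C[Si](C)(C)C/C1=C/C[C@H](O)[C@@](C)(O)[C@H]2[C@@H]3[C@@H]([C@H](C)CO)C[C@H](C)C(OCC)=C3[C@@H](C1)O2 | intermediate
38 | C16 primary triflate | C[Si](C)(C)C/C1=C/C[C@H](O)[C@@](C)(O)[C@H]2[C@@H]3[C@@H]([C@H](C)COS(=O)(=O)C(F)(F)F)C[C@H](C)C(OCC)=C3[C@@H](C1)O2 | intermediate (not isolated)
39 | tetracyclic oxepane with free C4–OH | C[Si](C)(C)C/C1=C/C[C@H](O)[C@@]2(C)OC[C@@H](C)[C@H]3C[C@H](C)C(OCC)=C4[C@@H]3[C@H]2O[C@@H]4C1 | intermediate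
40 | C4 acetate | C[Si](C)(C)C/C1=C/C[C@H](OC(C)=O)[C@@]2(C)OC[C@@H](C)[C@H]3C[C@H](C)C(OCC)=C4[C@@H]3[C@H]2O[C@@H]4C1 | intermediate
41 | C11 ketone (cis ring fusion) | C[Si](C)(C)C/C1=C/C[C@H](OC(C)=O)[C@@]2(C)OC[C@@H](C)[C@H]3C[C@H](C)C(=O)[C@H]4[C@@H]3[C@H]2O[C@@H]4C1 | intermediate
42 | C11 alcohol | C[Si](C)(C)C/C1=C/C[C@H](OC(C)=O)[C@@]2(C)OC[C@@H](C)[C@H]3C[C@H](C)[C@H](O)[C@H]4[C@@H]3[C@H]2O[C@@H]4C1 | intermediate
43 | (R)-2-hydroxyoctanoic acid | CCCCCC[C@@H](O)C(=O)O | starting material
44 | triethylsilyl (R)-2-(triethylsilyloxy)octanoate | CCCCCC[C@@H](O[Si](CC)(CC)CC)C(=O)O[Si](CC)(CC)CC | intermediate (not isolated)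
45 | (R)-2-(triethylsilyloxy)octanoic acid | CCCCCC[C@@H](O[Si](CC)(CC)CC)C(=O)O | intermediate
46 | C11 (R)-2-(triethylsilyloxy)octanoate of 42 | C[Si](C)(C)C/C1=C/C[C@H](OC(C)=O)[C@@]2(C)OC[C@@H](C)[C@H]3C[C@H](C)[C@H](OC(=O)[C@H](O[Si](CC)(CC)CC)CCCCCC)[C@H]4[C@@H]3[C@H]2O[C@@H]4C1 | intermediate
47 | CNP0132024.3 | C=C1CC[C@H](OC(C)=O)[C@@]2(C)OC[C@@H](C)[C@H]3C[C@H](C)[C@H](OC(=O)[C@H](O)CCCCCC)[C@H]4[C@@H]3[C@H]2O[C@@H]4C1 | target

Total step count: 27. Longest linear sequence: 25 steps (steps 1–14, 16–24, 26 and 27; steps 15 and 25 prepare side components).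

Steps most likely to fail

Step 13. The carbenoid may be diverted before or after ylide formation: C–H insertion, capture by a silyl ether oxygen, or a [1,2] shift in place of the [2,3] shift. The fallback keeps the same bond‑forming event but uses a stabilised carbenoid, which is slower to insert and more selective for ylide formation. It sets out from acid 19. Activation with carbonyldiimidazole and treatment with the magnesium salt of monomethyl malonate (Masamune homologation) would give the β‑keto ester F1. Diazo transfer with p‑acetamidobenzenesulfonyl azide and Et3N would give the diazo keto ester F2. Rh2(OAc)4 in CH2Cl2 would then give the bicyclic keto ester F3 by the same ylide formation and [2,3] shift, with the ester on C9. Krapcho demethoxycarbonylation (LiCl, wet DMSO, 130 °C) removes the ester; C9 cannot change configuration because the bridge fixes it, and the route is rejoined at ketone 24.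

Step 19. Facial selectivity of borane addition to the freely rotating isopropenyl group may be poor, which would leave C15 as a mixture. The fallback replaces substrate‑controlled hydroboration by reagent‑controlled hydrogenation of an allylic alcohol. It sets out from methyl ketone 32. Kinetic enolisation at the methyl group (KN(SiMe3)2, N‑(5‑chloropyridin‑2‑yl)bis(trifluoromethanesulfonimide), −78 °C) would give the vinyl triflate F4. Stille coupling with (tributylstannyl)methanol (Pd(PPh3)4, LiCl) would give the 2‑substituted allylic alcohol F5. Hydroxyl‑directed hydrogenation with Ru(OAc)2(BINAP), the ligand antipode chosen to match, would then deliver C15 and rejoin the route at alcohol 36; the allylsilane and enol ether alkenes carry no directing group and should stay untouched.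

Step 21. Chemoselectivity may be lost between the primary and the secondary C4 hydroxyl during triflation, or some closure may occur through the C4 oxygen. The fallback masks C4 before the ring is closed and sets out from triol 37. Selective silylation of the primary hydroxyl (t‑BuMe2SiCl, imidazole) would give the silyl ether F6. Acetylation of the C4 hydroxyl (Ac2O, DMAP; the tertiary hydroxyl does not react) would give the acetate F7. Buffered fluoride (Bu4NF, AcOH) would free the primary alcohol F8. Triflation with Tf2O and 2,6‑lutidine can then be attacked only by the tertiary C3 hydroxyl, which rejoins the route at acetate 40.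

Further compounds
F1 | step 13 | methyl 4-[(2R,3S,4S,6R)-3-methyl-3,4-bis(triethylsilyloxy)-6-[3-(trimethylsilyl)prop-1-en-2-yl]tetrahydro-2H-pyran-2-yl]-3-oxobutanoate | C=C(C[Si](C)(C)C)[C@H]1C[C@H](O[Si](CC)(CC)CC)[C@@](C)(O[Si](CC)(CC)CC)[C@@H](CC(=O)CC(=O)OC)O1
F2 | step 13 | methyl 2-diazo-4-[(2R,3S,4S,6R)-3-methyl-3,4-bis(triethylsilyloxy)-6-[3-(trimethylsilyl)prop-1-en-2-yl]tetrahydro-2H-pyran-2-yl]-3-oxobutanoate | C=C(C[Si](C)(C)C)[C@H]1C[C@H](O[Si](CC)(CC)CC)[C@@](C)(O[Si](CC)(CC)CC)[C@@H](CC(=O)C(=[N+]=[N-])C(=O)OC)O1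
F3 | step 13 | C9 methoxycarbonyl derivative of bridged oxonene furanone 24 | C[Si](C)(C)C/C1=C/C[C@H](O[Si](CC)(CC)CC)[C@@](C)(O[Si](CC)(CC)CC)[C@H]2CC(=O)[C@@](C(=O)OC)(C1)O2
F4 | step 19 | C15 vinyl triflate from methyl ketone 32 | C[Si](C)(C)C/C1=C/C[C@H](O[Si](CC)(CC)CC)[C@@](C)(O[Si](CC)(CC)CC)[C@H]2[C@@H]3[C@@H](C(=C)OS(=O)(=O)C(F)(F)F)C[C@H](C)C(OCC)=C3[C@@H](C1)O2
F5 | step 19 | C14 3-hydroxyprop-1-en-2-yl tricycle (2-substituted allylic alcohol) | C[Si](C)(C)C/C1=C/C[C@H](O[Si](CC)(CC)CC)[C@@](C)(O[Si](CC)(CC)CC)[C@H]2[C@@H]3[C@@H](C(=C)CO)C[C@H](C)C(OCC)=C3[C@@H](C1)O2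
F6 | step 21 | C16 tert-butyldimethylsilyl ether of triol 37 | C[Si](C)(C)C/C1=C/C[C@H](O)[C@@](C)(O)[C@H]2[C@@H]3[C@@H]([C@H](C)CO[Si](C)(C)C(C)(C)C)C[C@H](C)C(OCC)=C3[C@@H](C1)O2
F7 | step 21 | C4 acetate of F6 | C[Si](C)(C)C/C1=C/C[C@H](OC(C)=O)[C@@](C)(O)[C@H]2[C@@H]3[C@@H]([C@H](C)CO[Si](C)(C)C(C)(C)C)C[C@H](C)C(OCC)=C3[C@@H](C1)O2
F8 | step 21 | C4 acetate with free C3 and C16 hydroxyls | C[Si](C)(C)C/C1=C/C[C@H](OC(C)=O)[C@@](C)(O)[C@H]2[C@@H]3[C@@H]([C@H](C)CO)C[C@H](C)C(OCC)=C3[C@@H](C1)O2
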